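Ring numbering: C1 (OAc), C2, C3 (Me), C4, C5, C6, C7 (enal carbon), C8 (CHO-bearing), C9; C10 is the side-chain methine. The route hinges on the C8–C9 bond of the nine-membered ring. C8 carries a carboxyl-level carbon and C9 the branched C10, so once C10 is drawn as an exomethylene carbon, the γ,δ-unsaturated acid left by an Ireland–Claisen rearrangement appears. A single [3,3] shift shrinks a thirteen-membered allylic lactone to the cyclononadiene, makes C8–C9 and sets C8 and C9 from C1. Precursor 26 already contains both ring alkenes. Its C1 oxygen is a TES ether, orthogonal to the primary TBS ether, so that free C1–OH can later steer hydrogenation at C10.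

Key step: step 15

Assumption: (R)-TRIP is taken to send allenylboronate 9 to the Re face of enal 8, the sense known for aryl and alkenyl aldehydes; were the sense opposite, (S)-TRIP would be used.

Step 1
Reactants: 1 but-2-yne-1,4-diol
Product: 2 4-[(4-methoxybenzyl)oxy]but-2-yn-1-ol
Conditions: NaH (1 equiv), PMBCl (1 equiv), Bu4NI (cat), THF–DMF, 0 °C to rt, 1 in threefold excess
Reagents that add atoms: 4-methoxybenzyl chloride, COc1ccc(CCl)cc1
Why: Williamson etherification of a symmetrical diol used in excess should stop at the mono-ether and marks from the outset the oxygen that ends as the lactone oxygen.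

Step 2
Reactants: 2 4-[(4-methoxybenzyl)oxy]but-2-yn-1-ol
Product: 4 (Z)-3-iodo-4-[(4-methoxybenzyl)oxy]but-2-en-1-ol, via cyclic vinylalanate 3 (not isolated)
Conditions: Red-Al, THF, 0 °C; then I2, THF, −78 °C; aqueous work-up
Reagents that add atoms: iodine, II
Why: Hydroxyl-directed trans-hydroalumination of the propargylic alcohol puts aluminium on the distal alkyne carbon within a five-membered ring, and iodinolysis with retention leaves iodine cis to CH2OH, so the two CH2O carbons (future C1 and the lactone CH2) are locked trans.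

Step 3
Reactants: 4 (Z)-3-iodo-4-[(4-methoxybenzyl)oxy]but-2-en-1-ol, 5 5-bromo-2-methylpent-2-ene
Product: 7 (E)-3-{[(4-methoxybenzyl)oxy]methyl}-7-methylocta-2,6-dien-1-ol, via homoprenylzinc bromide 6 (not isolated)
Conditions: 5, Zn dust, LiCl, THF, 45 °C; then 4, Pd(OAc)2 (2 mol %), SPhos (4 mol %), THF, rt
Reagents that add atoms: none
Why: Negishi sp3–sp2 cross-coupling replaces iodine with retention of alkene geometry and tolerates the free hydroxyl, which fixes the C9=C10 alkene with the homoprenyl group cis to future C1.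

Step 4
Reactants: 7 (E)-3-{[(4-methoxybenzyl)oxy]methyl}-7-methylocta-2,6-dien-1-ol
Product: 8 (E)-3-{[(4-methoxybenzyl)oxy]methyl}-7-methylocta-2,6-dienal
Conditions: activated MnO2, CH2Cl2, rt
Reagents that add atoms: none
Why: Allylic oxidation with manganese dioxide acts only on the allylic alcohol, stops at the aldehyde and should not scramble the trisubstituted alkene.

Step 5
Reactants: 8 (E)-3-{[(4-methoxybenzyl)oxy]methyl}-7-methylocta-2,6-dienal, 9 allenylboronic acid pinacol ester
Product: 11 (4R,5E)-6-{[(4-methoxybenzyl)oxy]methyl}-10-methylundeca-5,9-dien-1-yn-4-ol, via pinacol borate ester 10 (not isolated)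
Conditions: (R)-TRIP (10 mol %), 4 Å MS, toluene, −20 °C; aq NaHCO3 work-up
Reagents that add atoms: none
Why: Chiral phosphoric acid catalysed propargylboration through a closed six-membered SE2′ transition state delivers the allenyl unit as a propargyl group to the Re face of the aldehyde and so sets C1 as R, the only stereocentre that comes from an external chiral source.

Step 6
Reactants: 11 (4R,5E)-6-{[(4-methoxybenzyl)oxy]methyl}-10-methylundeca-5,9-dien-1-yn-4-ol
Product: 12 (4R,5E)-6-{[(4-methoxybenzyl)oxy]methyl}-10-methyl-4-[(triethylsilyl)oxy]undeca-5,9-dien-1-yne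
Conditions: TESCl, imidazole, CH2Cl2, 0 °C
Reagents that add atoms: chlorotriethylsilane, CC[Si](Cl)(CC)CC
Why: Silyl ether protection with TES gives a C1 group that survives organometallic, oxidative and basic steps yet can later be removed in the presence of primary TBS ethers.

Step 7
Reactants: 1 but-2-yne-1,4-diol
Product: 13 4-[(tert-butyldimethylsilyl)oxy]but-2-yn-1-ol
Conditions: NaH (1 equiv), THF, rt; then TBSCl (1 equiv)
Reagents that add atoms: tert-butyldimethylsilyl chloride, CC(C)(C)[Si](C)(C)Cl
Why: Monosilylation through the sparingly soluble monosodium alkoxide of a symmetrical diol should favour the mono-TBS ether, whose oxygen becomes the C7 CH2O group.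

Step 8
Reactants: 13 4-[(tert-butyldimethylsilyl)oxy]but-2-yn-1-ol
Product: 15 (Z)-4-[(tert-butyldimethylsilyl)oxy]-3-iodobut-2-en-1-ol, via cyclic vinylalanate 14 (not isolated)
Conditions: Red-Al, THF, 0 °C; then I2, THF, −78 °C; aqueous work-up
Reagents that add atoms: iodine, II
Why: The same hydroxyl-directed trans-hydroalumination and iodinolysis places iodine on future C7, cis to the C5 carbinol carbon.

Step 9
Reactants: 15 (Z)-4-[(tert-butyldimethylsilyl)oxy]-3-iodobut-2-en-1-ol, 16 tert-butyl bromoacetate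
Product: 18 tert-butyl (E)-3-{[(tert-butyldimethylsilyl)oxy]methyl}-5-hydroxypent-3-enoate, via Reformatsky reagent 17 (not isolated)
Conditions: 16, Zn dust (TMSCl-activated), THF, 40 °C; then 15, Pd2(dba)3 (2.5 mol %), XPhos (10 mol %), THF, rt to 45 °C
Reagents that add atoms: none
Why: Palladium-catalysed Negishi-type coupling of a Reformatsky reagent with an alkenyl iodide proceeds with retention and puts C8 cis to C5, and the bulky tert-butyl ester keeps the cis hydroxy ester from closing to a δ-lactone.

Step 10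
Reactants: 18 tert-butyl (E)-3-{[(tert-butyldimethylsilyl)oxy]methyl}-5-hydroxypent-3-enoate
Product: 20 tert-butyl (E)-3-{[(tert-butyldimethylsilyl)oxy]methyl}-5-chloropent-3-enoate, via allylic mesylate 19 (not isolated)
Conditions: MsCl, 2,4,6-collidine, LiCl, DMF, 0 °C
Reagents that add atoms: lithium chloride, [Li+].[Cl-]
Why: Mesylation followed by in situ SN2 displacement with chloride converts a primary allylic alcohol into the chloride without allylic transposition or loss of alkene geometry.

Step 11
Reactants: 12 (4R,5E)-6-{[(4-methoxybenzyl)oxy]methyl}-10-methyl-4-[(triethylsilyl)oxy]undeca-5,9-dien-1-yne, 20 tert-butyl (E)-3-{[(tert-butyldimethylsilyl)oxy]methyl}-5-chloropent-3-enoate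
Product: 22 tert-butyl (3E,6E,9R,10E)-3-{[(tert-butyldimethylsilyl)oxy]methyl}-11-{[(4-methoxybenzyl)oxy]methyl}-7,15-dimethyl-9-[(triethylsilyl)oxy]hexadeca-3,6,10,14-tetraenoate, via alkenylalane 21 (not isolated)
Conditions: 12, Me3Al (3 equiv), Cp2ZrCl2 (0.3 equiv), ClCH2CH2Cl, 0 °C to rt; then 20, Pd(PPh3)4 (5 mol %), THF, rt
Reagents that add atoms: trimethylaluminium, C[Al](C)C
Why: Negishi zirconium-catalysed methylalumination adds Me and Al syn to the terminal alkyne and so fixes the E C3=C4 alkene, and palladium-catalysed alkenyl–allyl coupling then joins C4 to the primary terminus C5 of the π-allyl complex with retention of both alkene geometries.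

Step 12
Reactants: 22 the PMB ether named in step 11
Product: 23 tert-butyl (3E,6E,9R,10E)-3-{[(tert-butyldimethylsilyl)oxy]methyl}-11-(hydroxymethyl)-7,15-dimethyl-9-[(triethylsilyl)oxy]hexadeca-3,6,10,14-tetraenoate
Conditions: DDQ (1.3 equiv), CH2Cl2–pH 7 buffer (10:1), 0 °C
Reagents that add atoms: none
Why: Oxidative cleavage of the electron-rich PMB ether by DDQ under buffered conditions is orthogonal to both silyl ethers and the tert-butyl ester and should be much faster than any attack on the skipped diene.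

Step 13
Reactants: 23 the hydroxy tert-butyl ester named in step 12
Product: 25 (3E,6E,9R,10E)-3-{[(tert-butyldimethylsilyl)oxy]methyl}-11-(hydroxymethyl)-7,15-dimethyl-9-[(triethylsilyl)oxy]hexadeca-3,6,10,14-tetraenoic acid, via bis-TMS derivative 24 (not isolated)
Conditions: TMSOTf (4 equiv), 2,6-lutidine (6 equiv), CH2Cl2, 0 °C; then pH 5 citrate buffer–THF, 0 °C
Reagents that add atoms: none
Why: Silyl triflate mediated tert-butyl ester cleavage (loss of isobutene in a buffered aprotic medium) avoids strong aqueous acid, which would strip the TES ether, and base, which could move the β,γ-alkene into conjugation, and the transient TMS ester and TMS ether fall off in the mild work-up.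

Step 14
Reactants: 25 the seco acid named in step 13
Product: 26 (4E,7E,10R,11E)-4-{[(tert-butyldimethylsilyl)oxy]methyl}-8-methyl-12-(4-methylpent-3-en-1-yl)-10-[(triethylsilyl)oxy]-1-oxacyclotrideca-4,7,11-trien-2-one
Conditions: PPh3, DIAD, toluene–THF, 0 °C to rt, slow addition of 25 (final about 1 mM)
Reagents that add atoms: none
Why: Mitsunobu macrolactonisation activates the primary allylic alcohol and not the acid, so the β,γ-unsaturated carboxyl group never becomes an acidic acylating species that could isomerise, and high dilution favours the thirteen-membered ring.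

Step 15
Reactants: 26 the thirteen-membered allylic lactone named in step 14
Product: 29 (1R,3E,6E,8R,9S)-7-{[(tert-butyldimethylsilyl)oxy]methyl}-3-methyl-9-(6-methylhepta-1,5-dien-2-yl)-1-[(triethylsilyl)oxy]cyclonona-3,6-diene-8-carboxylic acid (overview numbering), via Z silyl ketene acetal 27 (not isolated), via trimethylsilyl ester 28 (not isolated)
Conditions: LDA (1.2 equiv), THF–DMPU (55:45), −78 °C; TMSCl, −78 to 0 °C; toluene, 80 °C; aq NH4Cl–THF
Reagents that add atoms: none
Why: Deprotonation at C8, the only position that is both α to the carbonyl and allylic, in the dipolar THF–DMPU medium and O-silylation should give the Z silyl ketene acetal 27 (C7 cis to OSi, trans to the ring oxygen), which on warming undergoes a concerted suprafacial [3,3] shift that forms C8–C9, breaks the allylic CH2–O bond and leaves C10=CH2 and a silyl ester. The closest known reaction type is the Ireland–Claisen rearrangement run as a four-atom ring contraction of a macrocyclic allylic lactone. The nine-membered carbocycle is closed transannularly, inside the thirteen-membered ring, through a six-centre chair, so no end-to-end medium-ring cyclisation is involved. C9 is controlled by C1: with C1–H eclipsing the C9=C10 bond to avoid allylic 1,3-strain against the homoprenyl group, the silyloxy group shields one alkene face and C2, through which C8 is tethered, lies on the other, so C8 bonds anti to oxygen. C8 is controlled by the chair, in which the Z ketene acetal and the C9=C10 alkene with C1 trans to CH2O place both ring branches (C7 and C1) equatorial and give the trans C8-carboxyl/C9-alkenyl relation of 37. The step needs ketene acetal geometry, chair over boat and one alkene face, which the cosolvent, the diequatorial tether and the C1 stereocentre should secure, while the C3=C4 (E) and C6=C7 alkenes pass through unchanged.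

Step 16
Reactants: 29 the cyclononadiene acid named in step 15
Product: 30 [(1R,3E,6E,8R,9S)-7-{[(tert-butyldimethylsilyl)oxy]methyl}-3-methyl-9-(6-methylhepta-1,5-dien-2-yl)-1-[(triethylsilyl)oxy]cyclonona-3,6-dien-8-yl]methanol
Conditions: LiAlH4, Et2O, 0 °C to rt
Reagents that add atoms: none
Why: Hydride reduction of the acid with LiAlH4 leaves silyl ethers and unactivated alkenes untouched and should not disturb C8, because the carboxylate formed first is not enolised.

Step 17
Reactants: 30 the primary alcohol named in step 16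
Product: 31 (1R,3E,6E,8R,9S)-7,8-bis{[(tert-butyldimethylsilyl)oxy]methyl}-3-methyl-9-(6-methylhepta-1,5-dien-2-yl)-1-[(triethylsilyl)oxy]cyclonona-3,6-diene
Conditions: TBSCl, imidazole, DMF, rt
Reagents that add atoms: tert-butyldimethylsilyl chloride, CC(C)(C)[Si](C)(C)Cl
Why: Silyl ether protection turns the C8 arm into a bulky, non-coordinating group, so that it cannot compete as a director in step 19.

Step 18
Reactants: 31 the tris-silyl ether named in step 17
Product: 32 (1R,3E,6E,8R,9S)-7,8-bis{[(tert-butyldimethylsilyl)oxy]methyl}-3-methyl-9-(6-methylhepta-1,5-dien-2-yl)cyclonona-3,6-dien-1-ol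
Conditions: PPTS (0.2 equiv), MeOH–CH2Cl2 (1:1), 0 °C
Reagents that add atoms: none
Why: Acid-catalysed methanolysis discriminates by the bulk at silicon, so the TES ether should go well before the primary TBS ethers and only C1–OH is freed under conditions mild enough for the strained diene.

Step 19
Reactants: 32 the C1 alcohol named in step 18
Product: 33 (1R,3E,6E,8R,9R)-7,8-bis{[(tert-butyldimethylsilyl)oxy]methyl}-3-methyl-9-[(2R)-6-methylhept-5-en-2-yl]cyclonona-3,6-dien-1-ol
Conditions: [Rh(nbd)(dppb)]BF4 (10 mol %), H2 (40 bar), CH2Cl2, rt, stopped after one equivalent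
Reagents that add atoms: none
Why: In this hydroxyl-directed hydrogenation with a cationic rhodium diphosphine complex the C1 hydroxyl, the only donor left, carries rhodium to the face of the 1,1-disubstituted C10 alkene on which C1 lies in the rotamer that keeps C9–H beside the homoprenyl chain (least allylic 1,2-strain), which makes C10 R, while the three trisubstituted alkenes should react far more slowly.

Step 20
Reactants: 33 the saturated C1 alcohol named in step 19
Product: 34 (1R,3E,6E,8R,9R)-7,8-bis{[(tert-butyldimethylsilyl)oxy]methyl}-3-methyl-9-[(2R)-6-methylhept-5-en-2-yl]cyclonona-3,6-dien-1-yl acetate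
Conditions: Ac2O, pyridine, DMAP (cat), CH2Cl2, rt
Reagents that add atoms: acetic anhydride, CC(=O)OC(C)=O
Why: DMAP-catalysed acetylation of the only free hydroxyl installs the C1 acetate before any aldehyde is present.

Step 21
Reactants: 34 the acetate named in step 20
Product: 35 (1R,3E,6E,8R,9R)-7,8-bis(hydroxymethyl)-3-methyl-9-[(2R)-6-methylhept-5-en-2-yl]cyclonona-3,6-dien-1-yl acetate
Conditions: HF·pyridine, pyridine, THF, 0 °C to rt
Reagents that add atoms: none
Why: Fluoride desilylation with buffered HF·pyridine removes both primary TBS ethers without an alkoxide stage, so the acetate should neither cleave nor migrate.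

Step 22
Reactants: 35 the diol named in step 21
Product: 37 (1R,3E,6E,8R,9R)-7,8-diformyl-3-methyl-9-[(2R)-6-methylhept-5-en-2-yl]cyclonona-3,6-dien-1-yl acetate (target CNP0113811.3), via bis-alkoxysulfonium salt 36 (not isolated)
Conditions: (COCl)2, DMSO, CH2Cl2, −78 °C; then Et3N, −78 to −20 °C
Reagents that add atoms: none
Why: Swern oxidation activates both hydroxyls before base is added, so the 1,4-diol cannot collapse to a lactol and on to a lactone, and the short cold exposure to amine should spare the epimerisable C8 centre.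

Compound list
1 | but-2-yne-1,4-diol | OCC#CCO | starting material
2 | 4-[(4-methoxybenzyl)oxy]but-2-yn-1-ol | OCC#CCOCc1ccc(OC)cc1 | intermediate
3 | cyclic vinylalanate from 2 (sodium 1-oxa-2-aluminacyclopent-3-ene ate complex, two 2-methoxyethoxy ligands, PMBOCH2 on the Al-bearing carbon) | [Na+].COCCO[Al-]1(OCCOC)OCC=C1COCc1ccc(OC)cc1 | intermediate
4 | (Z)-3-iodo-4-[(4-methoxybenzyl)oxy]but-2-en-1-ol | OC/C=C(\I)COCc1ccc(OC)cc1 | intermediate
5 | 5-bromo-2-methylpent-2-ene | CC(C)=CCCBr | starting material
6 | (4-methylpent-3-en-1-yl)zinc bromide | CC(C)=CCC[Zn]Br | intermediate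
7 | (E)-3-{[(4-methoxybenzyl)oxy]methyl}-7-methylocta-2,6-dien-1-ol | OC/C=C(\CCC=C(C)C)COCc1ccc(OC)cc1 | intermediate
8 | (E)-3-{[(4-methoxybenzyl)oxy]methyl}-7-methylocta-2,6-dienal | O=C/C=C(\CCC=C(C)C)COCc1ccc(OC)cc1 | intermediate
9 | allenylboronic acid pinacol ester | C=C=CB1OC(C)(C)C(C)(C)O1 | starting material
10 | pinacol borate ester of 11 | C#CC[C@@H](OB1OC(C)(C)C(C)(C)O1)/C=C(\CCC=C(C)C)COCc1ccc(OC)cc1 | intermediate
11 | (4R,5E)-6-{[(4-methoxybenzyl)oxy]methyl}-10-methylundeca-5,9-dien-1-yn-4-ol | C#CC[C@@H](O)/C=C(\CCC=C(C)C)COCc1ccc(OC)cc1 | intermediate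
12 | TES ether of 11 | C#CC[C@@H](O[Si](CC)(CC)CC)/C=C(\CCC=C(C)C)COCc1ccc(OC)cc1 | intermediate
13 | 4-[(tert-butyldimethylsilyl)oxy]but-2-yn-1-ol | OCC#CCO[Si](C)(C)C(C)(C)C | intermediate
14 | cyclic vinylalanate from 13 | [Na+].COCCO[Al-]1(OCCOC)OCC=C1CO[Si](C)(C)C(C)(C)C | intermediate
15 | (Z)-4-[(tert-butyldimethylsilyl)oxy]-3-iodobut-2-en-1-ol | OC/C=C(\I)CO[Si](C)(C)C(C)(C)C | intermediate
16 | tert-butyl bromoacetate | CC(C)(C)OC(=O)CBr | starting material
17 | (2-tert-butoxy-2-oxoethyl)zinc bromide | CC(C)(C)OC(=O)C[Zn]Br | intermediate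
18 | tert-butyl (E)-3-{[(tert-butyldimethylsilyl)oxy]methyl}-5-hydroxypent-3-enoate | OC/C=C(\CC(=O)OC(C)(C)C)CO[Si](C)(C)C(C)(C)C | intermediate
19 | methanesulfonate of 18 | CS(=O)(=O)OC/C=C(\CC(=O)OC(C)(C)C)CO[Si](C)(C)C(C)(C)C | intermediate
20 | tert-butyl (E)-3-{[(tert-butyldimethylsilyl)oxy]methyl}-5-chloropent-3-enoate | ClC/C=C(\CC(=O)OC(C)(C)C)CO[Si](C)(C)C(C)(C)C | intermediate
21 | (E)-alkenyl(dimethyl)alane from 12 (Al on C4, new methyl on C3) | C[Al](C)/C=C(C)/C[C@@H](O[Si](CC)(CC)CC)/C=C(\CCC=C(C)C)COCc1ccc(OC)cc1 | intermediate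
22 | tert-butyl (3E,6E,9R,10E)-3-(TBSO-methyl)-11-(PMBO-methyl)-7,15-dimethyl-9-(TESO)hexadeca-3,6,10,14-tetraenoate | CC(C)(C)OC(=O)C/C(CO[Si](C)(C)C(C)(C)C)=C\C/C=C(C)/C[C@@H](O[Si](CC)(CC)CC)/C=C(\CCC=C(C)C)COCc1ccc(OC)cc1 | intermediate
23 | tert-butyl (3E,6E,9R,10E)-3-(TBSO-methyl)-11-(hydroxymethyl)-7,15-dimethyl-9-(TESO)hexadeca-3,6,10,14-tetraenoate | CC(C)(C)OC(=O)C/C(CO[Si](C)(C)C(C)(C)C)=C\C/C=C(C)/C[C@@H](O[Si](CC)(CC)CC)/C=C(\CCC=C(C)C)CO | intermediate
24 | trimethylsilyl ester and primary trimethylsilyl ether of 25 | C[Si](C)(C)OC(=O)C/C(CO[Si](C)(C)C(C)(C)C)=C\C/C=C(C)/C[C@@H](O[Si](CC)(CC)CC)/C=C(\CCC=C(C)C)CO[Si](C)(C)C | intermediate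
25 | (3E,6E,9R,10E)-3-(TBSO-methyl)-11-(hydroxymethyl)-7,15-dimethyl-9-(TESO)hexadeca-3,6,10,14-tetraenoic acid | OC(=O)C/C(CO[Si](C)(C)C(C)(C)C)=C\C/C=C(C)/C[C@@H](O[Si](CC)(CC)CC)/C=C(\CCC=C(C)C)CO | intermediate
26 | (4E,7E,10R,11E)-4-(TBSO-methyl)-8-methyl-12-(4-methylpent-3-en-1-yl)-10-(TESO)-1-oxacyclotrideca-4,7,11-trien-2-one | O=C1C/C(CO[Si](C)(C)C(C)(C)C)=C\C/C=C(C)/C[C@@H](O[Si](CC)(CC)CC)/C=C(CCC=C(C)C)/CO1 | intermediate
27 | Z trimethylsilyl ketene acetal of 26 (C7 cis to OSi) | C[Si](C)(C)O/C1=C\C(CO[Si](C)(C)C(C)(C)C)=C/C/C=C(C)/C[C@@H](O[Si](CC)(CC)CC)/C=C(CCC=C(C)C)/CO1 | intermediate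
28 | trimethylsilyl ester of 29 | CC[Si](CC)(CC)O[C@@H]1C/C(C)=C/C/C=C(/CO[Si](C)(C)C(C)(C)C)[C@H](C(=O)O[Si](C)(C)C)[C@H]1C(=C)CCC=C(C)C | intermediate
29 | (1R,3E,6E,8R,9S)-cyclononadiene C8 acid with C10 exomethylene, 1-OTES, 7-CH2OTBS | CC[Si](CC)(CC)O[C@@H]1C/C(C)=C/C/C=C(/CO[Si](C)(C)C(C)(C)C)[C@H](C(=O)O)[C@H]1C(=C)CCC=C(C)C | intermediate
30 | C8 hydroxymethyl compound (1R,8R,9S), 1-OTES, 7-CH2OTBS | CC[Si](CC)(CC)O[C@@H]1C/C(C)=C/C/C=C(/CO[Si](C)(C)C(C)(C)C)[C@H](CO)[C@H]1C(=C)CCC=C(C)C | intermediate
31 | 7,8-bis(TBSO-methyl) 1-OTES compound (1R,8R,9S) | CC[Si](CC)(CC)O[C@@H]1C/C(C)=C/C/C=C(/CO[Si](C)(C)C(C)(C)C)[C@H](CO[Si](C)(C)C(C)(C)C)[C@H]1C(=C)CCC=C(C)C | intermediate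
32 | 7,8-bis(TBSO-methyl) C1 alcohol with C10 exomethylene (1R,8R,9S) | O[C@@H]1C/C(C)=C/C/C=C(/CO[Si](C)(C)C(C)(C)C)[C@H](CO[Si](C)(C)C(C)(C)C)[C@H]1C(=C)CCC=C(C)C | intermediate
33 | 7,8-bis(TBSO-methyl) C1 alcohol with (10R) side chain (1R,8R,9R) | O[C@@H]1C/C(C)=C/C/C=C(/CO[Si](C)(C)C(C)(C)C)[C@H](CO[Si](C)(C)C(C)(C)C)[C@H]1[C@H](C)CCC=C(C)C | intermediate
34 | C1 acetate of 33 | CC(=O)O[C@@H]1C/C(C)=C/C/C=C(/CO[Si](C)(C)C(C)(C)C)[C@H](CO[Si](C)(C)C(C)(C)C)[C@H]1[C@H](C)CCC=C(C)C | intermediate
35 | 7,8-bis(hydroxymethyl) C1 acetate | CC(=O)O[C@@H]1C/C(C)=C/C/C=C(/CO)[C@H](CO)[C@H]1[C@H](C)CCC=C(C)C | intermediate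
36 | bis(dimethylalkoxysulfonium) dichloride of 35 | CC(=O)O[C@@H]1C/C(C)=C/C/C=C(/CO[S+](C)C)[C@H](CO[S+](C)C)[C@H]1[C@H](C)CCC=C(C)C.[Cl-].[Cl-] | intermediate
37 | (1R,3E,6E,8R,9R)-7,8-diformyl-3-methyl-9-[(2R)-6-methylhept-5-en-2-yl]cyclonona-3,6-dien-1-yl acetate | CC(=O)O[C@@H]1C/C(C)=C/C/C=C(/C=O)[C@H](C=O)[C@H]1[C@H](C)CCC=C(C)C | target

Total steps: 22. Longest linear sequence: 18 steps (steps 1–6, then 11–22).

Steps most likely to fail

Step 15. Ketene acetal geometry may erode inside the ring. The rearrangement may leak through a boat. The lithium dienolate may drift into conjugation before it is silylated. Each of these weakens control at C8 and C9. The fallback sets out from 26 and moves stereocontrol from the substrate to a reagent. Soft enolisation uses the bromoborane made from C2-symmetric N,N′-bis{[3,5-bis(trifluoromethyl)phenyl]sulfonyl}-1,2-diphenylethane-1,2-diamine, taking the enantiomer that reinforces the C1 bias, and a tertiary amine at −78 °C. The amine and solvent pair is chosen for the enolate with C7 cis to O–B. This should give the boron ketene acetal F1. Its [3,3] shift runs below room temperature and should give the acyloxyborane F2, and hydrolysis comes back to the route at 29.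

Step 19. The rhodium chelate may form through the other C9–C10 rotamer, so that hydrogen reaches the wrong face of the C10 alkene. The C3=C4 alkene, also homoallylic to the C1 hydroxyl, may be saturated as well. The fallback sets out from 30, where C1 is still silylated and the C8 hydroxymethyl group is the only donor. In any given rotamer that arm lies on the alkene face opposite to C1, and it is remote from C3=C4. The hindered trisubstituted C6=C7 alkene should lag behind. Directed hydrogenation there should give the saturated primary alcohol F3. Silylation with TBSCl gives the saturated tris-silyl ether F4, and TES methanolysis as in step 18 comes back to the route at 33.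

Step 14. Intermolecular esterification may outrun ring closure, or the activated allylic alcohol may be captured by the hydrazide. The fallback sets out from 25 and activates the other end of the chain. A Shiina macrolactonisation (slow addition to 2-methyl-6-nitrobenzoic anhydride and DMAP in CH2Cl2 at rt) passes through the mixed anhydride F5 and comes back to the route at 26.

Further compounds
F1 | step 15 | boron ketene acetal of 26 bearing the trans-diphenyl bis-sulfonamide diazaborolidine (structures F1 and F2 do not show the hand of this group) | O=S(=O)(c1cc(C(F)(F)F)cc(C(F)(F)F)c1)N1B(O/C2=C\C(CO[Si](C)(C)C(C)(C)C)=C/C/C=C(C)/C[C@@H](O[Si](CC)(CC)CC)/C=C(CCC=C(C)C)/CO2)N(S(=O)(=O)c2cc(C(F)(F)F)cc(C(F)(F)F)c2)C(c2ccccc2)C1c1ccccc1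
F2 | step 15 | acyloxyborane of 29 bearing the same diazaborolidine | CC[Si](CC)(CC)O[C@@H]1C/C(C)=C/C/C=C(/CO[Si](C)(C)C(C)(C)C)[C@H](C(=O)OB2N(S(=O)(=O)c3cc(C(F)(F)F)cc(C(F)(F)F)c3)C(c3ccccc3)C(c3ccccc3)N2S(=O)(=O)c2cc(C(F)(F)F)cc(C(F)(F)F)c2)[C@H]1C(=C)CCC=C(C)C
F3 | step 19 | saturated primary alcohol (1-OTES, 7-CH2OTBS, 8-CH2OH, 10R side chain) | CC[Si](CC)(CC)O[C@@H]1C/C(C)=C/C/C=C(/CO[Si](C)(C)C(C)(C)C)[C@H](CO)[C@H]1[C@H](C)CCC=C(C)C
F4 | step 19 | saturated tris-silyl ether (1-OTES, 7,8-bis-CH2OTBS, 10R side chain) | CC[Si](CC)(CC)O[C@@H]1C/C(C)=C/C/C=C(/CO[Si](C)(C)C(C)(C)C)[C@H](CO[Si](C)(C)C(C)(C)C)[C@H]1[C@H](C)CCC=C(C)C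
F5 | step 14 | mixed anhydride of 25 and 2-methyl-6-nitrobenzoic acid | Cc1cccc([N+](=O)[O-])c1C(=O)OC(=O)C/C(CO[Si](C)(C)C(C)(C)C)=C\C/C=C(C)/C[C@@H](O[Si](CC)(CC)CC)/C=C(\CCC=C(C)C)CO
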